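The 14-membered carbocycle is disconnected at the ring CH2–CH2 bond that joins the allylic carbon of the exocyclic methylene unit (C9) to the carbon next to the epoxide CH (C10): a head-to-tail isoprenoid junction lying between two allyl systems. The key step makes this bond and the macrocycle in one operation, by intramolecular alkylation of a C10 phenylsulfonyl-stabilised allyl anion with a 2-(siloxyalkyl)allyl chloride whose two CH2 termini are equivalent; the sulfone is then excised. The open-chain precursor grows from (R)-limonene, whose stereocentre and isopropenyl group become C1 and C15–C17. A late double epoxidation with epoxy-acid lactonisation sets C3, C4, C11 and C12.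

Key step: step 12

Remark (locants): cembrane numbering is used; C1 = ring carbon bearing the propanoate branch (C15, with C16 = carbonyl carbon and C17 = its methyl), C3 = lactone O–CH, C4 = C(OH)CH3 (methyl C18), C7 = CHOH, C8 = C(=C19H2), C9 and C10 = the two ring CH2 groups between C8 and the epoxide, C11/C12 = epoxide CH/C(CH3) (methyl C20), C13 and C14 = ring CH2 groups back to C1; the target is 1R,3R,4S,7R,11S,12S,15S; TBS = tert-butyldimethylsilyl.

Remark (stereochemistry carried as mixtures): C15 is carried as both epimers from step 1 to step 16 and is set in step 17; the C3 carbinol centre of 8 to 16 and C10 of 24 are left unassigned because later steps erase them.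

Remark (assumption): the L-fructose-derived enantiomer of the Shi ketone (ent-Shi ketone) is taken to be available as a catalyst.

Step 1
Reactants: 1 (R)-(+)-limonene
Product: 3 (4R)-p-menth-1-en-9-ol (both C15 epimers), via alkylborane 2 (not isolated)
Conditions: 9-BBN, THF, 0 °C to rt; then NaOH, H2O2, 0 °C
Reagents that add atoms: hydrogen peroxide, OO
Why: Hydroboration–oxidation with the bulky 9-BBN should take only the 1,1-disubstituted isopropenyl alkene in the anti-Markovnikov sense and leave the trisubstituted ring alkene, which places the C16 oxygen; C15 forms without control and is set in step 17.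

Step 2
Reactants: 3 (4R)-p-menth-1-en-9-ol
Product: 4 TBS ether of 3
Conditions: TBSCl, imidazole, DMF, rt
Reagents that add atoms: tert-butyldimethylsilyl chloride, CC(C)(C)[Si](C)(C)Cl
Why: O-Silylation of the primary alcohol masks the C16 oxygen through the organometallic, hydride, sulfonylation and strong-base steps that follow.

Step 3
Reactants: 4 TBS ether of 3
Product: 6 (3R)-3-[1-(tert-butyldimethylsilyloxy)propan-2-yl]-6-oxoheptanal, via ozonide 5 (not isolated)
Conditions: O3, CH2Cl2, −78 °C; then Me2S, −78 °C to rt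
Reagents that add atoms: ozone, [O-][O+]=O
Why: Ozonolysis with reductive work-up cleaves the only alkene, so that the ring carbons become the C3 aldehyde and the C12 methyl ketone, while the limonene stereocentre (now C1) is β to the aldehyde and cannot epimerise.

Step 4
Reactants: 6 keto aldehyde; 7 2-bromopropene
Product: 8 (5R)-5-[1-(tert-butyldimethylsilyloxy)propan-2-yl]-7-hydroxy-8-methylnon-8-en-2-one
Conditions: CrCl2, NiCl2 (cat.), DMF, rt
Reagents that add atoms: none
Why: The Nozaki–Hiyama–Kishi reaction adds the isopropenyl unit (C4, C18, C5) to the aldehyde only, under non-basic conditions that spare the methyl ketone from aldol reactions; the new C3 carbinol centre is left uncontrolled because step 8 erases it.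

Step 5
Reactants: 8 keto alcohol; 9 triethyl phosphonoacetate
Product: 10 ethyl (2E,6R)-6-[1-(tert-butyldimethylsilyloxy)propan-2-yl]-8-hydroxy-3,9-dimethyldeca-2,9-dienoate
Conditions: NaH (excess), THF, 0 °C to 60 °C
Reagents that add atoms: none
Why: Horner–Wadsworth–Emmons olefination of the methyl ketone adds C11 and C10 and should favour the E enoate (ester trans to the longer C13 chain); the minor Z isomer is removed by chromatography at this or the next stage.

Step 6
Reactants: 10 E enoate
Product: 11 (2E,6R)-6-[1-(tert-butyldimethylsilyloxy)propan-2-yl]-3,9-dimethyldeca-2,9-diene-1,8-diol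
Conditions: iBu2AlH, CH2Cl2, −78 °C
Reagents that add atoms: none
Why: 1,2-Reduction of the conjugated ester with the aluminium hydride gives the E primary allylic alcohol at C10 and leaves the silyl ether and the alkenes untouched.

Step 7
Reactants: 11 diol
Product: 14 (2E,6R)-6-[1-(tert-butyldimethylsilyloxy)propan-2-yl]-3,9-dimethyl-1-(phenylsulfonyl)deca-2,9-dien-8-ol, via mesylate 12 (not isolated), via allylic chloride 13 (not isolated)
Conditions: MsCl, 2,4,6-collidine, LiCl, DMF, 0 °C; then PhSO2Na, rt
Reagents that add atoms: sodium benzenesulfinate, [Na+].[O-]S(=O)c1ccccc1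
Why: Sulfonylation–chloride displacement converts the unhindered primary allylic alcohol faster than the hindered secondary C3 carbinol, and SN2 S-alkylation of the sulfinate at the primary carbon then installs the anion-stabilising sulfone at C10 without moving the E alkene.

Step 8
Reactants: 14 allylic sulfone; 15 ethyl vinyl ether
Product: 17 (4E,7R,10E)-7-[1-(tert-butyldimethylsilyloxy)propan-2-yl]-4,10-dimethyl-12-(phenylsulfonyl)dodeca-4,10-dienal, via allyl vinyl ether 16 (not isolated)
Conditions: Hg(OAc)2 (cat.), 15 as solvent, reflux; then toluene, 140 °C (sealed tube)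
Reagents that add atoms: none
Why: Vinyl transfer to the C3 alcohol and Claisen rearrangement through a chair transition state with the C2 chain equatorial should give the E C3=C4 alkene and the C7 aldehyde, adding C6 and C7 and erasing the C3 carbinol centre.

Step 9
Reactants: 17 aldehyde; 18 2-bromoallyl alcohol
Product: 19 (3R,6E,9R,12E)-9-[1-(tert-butyldimethylsilyloxy)propan-2-yl]-6,12-dimethyl-2-methylidene-14-(phenylsulfonyl)tetradeca-6,12-diene-1,3-diol
Conditions: CrCl2, NiCl2 (cat.), (S)-N-[2-(4-isopropyl-4,5-dihydrooxazol-2-yl)phenyl]methanesulfonamide, Et3N, THF, rt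
Reagents that add atoms: none
Why: In this asymmetric Nozaki–Hiyama–Kishi coupling the alkenylchromium species bound to the chiral sulfonamide ligand should add to the Si face of the aldehyde and set C7 as R, while bringing in C8, C9 and C19 as a 2-methylene-1,3-diol.

Step 10
Reactants: 19 diol
Product: 21 (3R,6E,9R,12E)-9-[1-(tert-butyldimethylsilyloxy)propan-2-yl]-1-chloro-6,12-dimethyl-2-methylidene-14-(phenylsulfonyl)tetradeca-6,12-dien-3-ol, via mesylate 20 (not isolated)
Conditions: MsCl, 2,4,6-collidine, LiCl, DMF, 0 °C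
Reagents that add atoms: lithium chloride, [Li+].[Cl-]
Why: Sulfonylation–chloride displacement is selective for the primary allylic alcohol over the secondary C7 carbinol and gives the 2-substituted allyl chloride without allylic shift.

Step 11
Reactants: 21 chloro alcohol
Product: 22 C7 TBS ether of 21
Conditions: TBSOTf, 2,6-lutidine, CH2Cl2, −78 °C
Reagents that add atoms: tert-butyldimethylsilyl trifluoromethanesulfonate, CC(C)(C)[Si](C)(C)OS(=O)(=O)C(F)(F)F
Why: O-Silylation of the C7 alcohol leaves the C10 methylene as the only acidic site for step 12 and keeps this alcohol from attacking the 3,4-epoxide in step 16.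

Step 12
Reactants: 22 open-chain chloro sulfone
Product: 24 (1R,3E,7R,11E)-7,16-bis(tert-butyldimethylsilyloxy)-10-(phenylsulfonyl)cembra-3,8(19),11-triene (C10 epimers), via lithiated sulfone 23 (not isolated)
Conditions: LiN(SiMe3)2, THF, 0 °C to rt; 22 added by syringe pump (high dilution)
Reagents that add atoms: none
Why: LiN(SiMe3)2 removes the C10 proton, which is both allylic and α to the sulfone, and the sulfonyl-stabilised allyl anion 23 displaces chloride from the 2-substituted allyl terminus to form the C9–C10 bond. The closest known reaction type is the intramolecular alkylation of a sulfone-stabilised allylic carbanion by an allylic halide, the classical way of joining prenyl units head to tail and of closing cembrane rings. The 14-membered carbocycle closes in the exo-tet mode at C9; attack at the other allyl terminus (C19, with allylic shift) gives the same constitution, so the electrophile poses no regiochemical question. The only new stereocentre, C10, is not controlled and is erased in step 13. The step needs α- rather than γ-alkylation of the anion (secured by the sulfonyl group and by the quaternary centre that attack through C12 would create), retention of the E C11=C12 geometry (the allyl sulfone anion keeps its configuration) and ring closure over oligomerisation (secured by slow addition at high dilution). No other acidic or electrophilic site competes, since both alcohols are silyl ethers.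

Step 13
Reactants: 24 macrocyclic sulfone
Product: 25 (1R,3E,7R,11E)-7,16-bis(tert-butyldimethylsilyloxy)cembra-3,8(19),11-triene
Conditions: Pd(dppp)Cl2 (cat.), LiBHEt3, THF, 0 °C
Reagents that add atoms: none
Why: In this palladium-catalysed reductive desulfonylation, zerovalent palladium ionises the allylic sulfone to a π-allyl complex and hydride is delivered to the less substituted terminus C10, so the E C11=C12 alkene stays in place and the C10 centre disappears.

Step 14
Reactants: 25 bis-silyl ether
Product: 26 (1R,3E,7R,11E)-7-(tert-butyldimethylsilyloxy)cembra-3,8(19),11-trien-16-ol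
Conditions: HF·pyridine, pyridine, THF, 0 °C
Reagents that add atoms: none
Why: Selective desilylation with buffered fluoride should cleave the primary C16 silyl ether well before the hindered secondary allylic C7 silyl ether.

Step 15
Reactants: 26 primary alcohol
Product: 28 (1R,3E,7R,11E)-7-(tert-butyldimethylsilyloxy)cembra-3,8(19),11-trien-16-oic acid, via aldehyde 27 (not isolated)
Conditions: TEMPO (cat.), PhI(OAc)2, MeCN/H2O, rt
Reagents that add atoms: water, O
Why: Oxoammonium (TEMPO) oxidation takes the primary alcohol through the aldehyde hydrate to the carboxylic acid without touching the alkenes or the silyl ether.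

Step 16
Reactants: 28 triene acid
Product: 30 7-O-TBS ether of the target as both C15 epimers, via bis-epoxy acid 29 (not isolated)
Conditions: ent-Shi ketone (cat.), KHSO5 (as Oxone), K2CO3, Bu4NHSO4, MeCN/CH2(OMe)2/aq. Na2B4O7 buffer, 0 °C; then NaH2PO4 work-up (pH 4 to 5), CH2Cl2, rt
Reagents that add atoms: potassium peroxymonosulfate, [K+].[O-]S(=O)(=O)OO
Why: Shi epoxidation with the L-fructose-derived ketone should deliver oxygen to the same face of both E trisubstituted alkenes to give the (3S,4S) and (11S,12S) epoxides while the hindered 1,1-disubstituted alkene is left, and the C16 acid then opens the 3,4-epoxide at its less substituted carbon C3 in a 6-exo attack with inversion, which gives the δ-lactone with C3 R and the C4 S tertiary alcohol.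

Step 17
Reactants: 30 lactone as C15 epimers
Product: 31 7-O-TBS ether of the target (15S)
Conditions: DBU, toluene, 40 °C
Reagents that add atoms: none
Why: Base-mediated epimerisation through the lactone enolate should converge both C15 epimers on the more stable isomer, in which the methyl group is equatorial and trans to the C1–C14 ring bond, which is 15S.

Step 18
Reactants: 31 silyl ether
Product: 32 target
Conditions: Bu4NF, AcOH, THF, 0 °C to rt
Reagents that add atoms: none
Why: Buffered fluoride desilylation frees the C7 alcohol without opening the epoxide or the lactone.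

Compound list

1 | (R)-(+)-limonene | CC1=CC[C@@H](CC1)C(C)=C | starting material
2 | 9-{2-[(1R)-4-methylcyclohex-3-en-1-yl]propyl}-9-borabicyclo[3.3.1]nonane (not isolated) | CC1=CC[C@@H](CC1)C(C)CB1C2CCCC1CCC2 | intermediate
3 | 2-[(1R)-4-methylcyclohex-3-en-1-yl]propan-1-ol, (4R)-p-menth-1-en-9-ol, both C15 epimers | CC1=CC[C@@H](CC1)C(C)CO | intermediate
4 | tert-butyl{2-[(1R)-4-methylcyclohex-3-en-1-yl]propoxy}dimethylsilane | CC1=CC[C@@H](CC1)C(C)CO[Si](C)(C)C(C)(C)C | intermediate
5 | secondary ozonide (1,2,4-trioxolane) across the former ring alkene of 4 (not isolated) | CC12CC[C@@H](C(C)CO[Si](C)(C)C(C)(C)C)CC(O1)OO2 | intermediate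
6 | (3R)-3-[1-(tert-butyldimethylsilyloxy)propan-2-yl]-6-oxoheptanal (C3 aldehyde, C12 methyl ketone) | CC(=O)CC[C@@H](C(C)CO[Si](C)(C)C(C)(C)C)CC=O | intermediate
7 | 2-bromopropene | CC(Br)=C | starting material
8 | (5R)-5-[1-(tert-butyldimethylsilyloxy)propan-2-yl]-7-hydroxy-8-methylnon-8-en-2-one (C3 carbinol epimers) | CC(=O)CC[C@@H](C(C)CO[Si](C)(C)C(C)(C)C)CC(O)C(C)=C | intermediate
9 | triethyl phosphonoacetate | CCOC(=O)CP(=O)(OCC)OCC | starting material
10 | ethyl (2E,6R)-6-[1-(tert-butyldimethylsilyloxy)propan-2-yl]-8-hydroxy-3,9-dimethyldeca-2,9-dienoate | CCOC(=O)/C=C(\C)CC[C@@H](C(C)CO[Si](C)(C)C(C)(C)C)CC(O)C(C)=C | intermediate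
11 | (2E,6R)-6-[1-(tert-butyldimethylsilyloxy)propan-2-yl]-3,9-dimethyldeca-2,9-diene-1,8-diol | OC/C=C(\C)CC[C@@H](C(C)CO[Si](C)(C)C(C)(C)C)CC(O)C(C)=C | intermediate
12 | C10 methanesulfonate of 11 (not isolated) | CS(=O)(=O)OC/C=C(\C)CC[C@@H](C(C)CO[Si](C)(C)C(C)(C)C)CC(O)C(C)=C | intermediate
13 | C10 allylic chloride from 11 (not isolated) | ClC/C=C(\C)CC[C@@H](C(C)CO[Si](C)(C)C(C)(C)C)CC(O)C(C)=C | intermediate
14 | (2E,6R)-6-[1-(tert-butyldimethylsilyloxy)propan-2-yl]-3,9-dimethyl-1-(phenylsulfonyl)deca-2,9-dien-8-ol | O=S(=O)(C/C=C(\C)CC[C@@H](C(C)CO[Si](C)(C)C(C)(C)C)CC(O)C(C)=C)c1ccccc1 | intermediate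
15 | ethyl vinyl ether | CCOC=C | starting material
16 | vinyl ether of 14 at the C3 oxygen (not isolated) | O=S(=O)(C/C=C(\C)CC[C@@H](C(C)CO[Si](C)(C)C(C)(C)C)CC(OC=C)C(C)=C)c1ccccc1 | intermediate
17 | (4E,7R,10E)-7-[1-(tert-butyldimethylsilyloxy)propan-2-yl]-4,10-dimethyl-12-(phenylsulfonyl)dodeca-4,10-dienal | O=S(=O)(C/C=C(\C)CC[C@@H](C(C)CO[Si](C)(C)C(C)(C)C)C/C=C(\C)CCC=O)c1ccccc1 | intermediate
18 | 2-bromoallyl alcohol (2-bromoprop-2-en-1-ol) | OCC(Br)=C | starting material
19 | (3R,6E,9R,12E)-9-[1-(tert-butyldimethylsilyloxy)propan-2-yl]-6,12-dimethyl-2-methylidene-14-(phenylsulfonyl)tetradeca-6,12-diene-1,3-diol (7R in cembrane numbering) | O=S(=O)(C/C=C(\C)CC[C@@H](C(C)CO[Si](C)(C)C(C)(C)C)C/C=C(\C)CC[C@@H](O)C(=C)CO)c1ccccc1 | intermediate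
20 | primary (C9) methanesulfonate of 19 (not isolated) | O=S(=O)(C/C=C(\C)CC[C@@H](C(C)CO[Si](C)(C)C(C)(C)C)C/C=C(\C)CC[C@@H](O)C(=C)COS(C)(=O)=O)c1ccccc1 | intermediate
21 | (3R,6E,9R,12E)-9-[1-(tert-butyldimethylsilyloxy)propan-2-yl]-1-chloro-6,12-dimethyl-2-methylidene-14-(phenylsulfonyl)tetradeca-6,12-dien-3-ol | O=S(=O)(C/C=C(\C)CC[C@@H](C(C)CO[Si](C)(C)C(C)(C)C)C/C=C(\C)CC[C@@H](O)C(=C)CCl)c1ccccc1 | intermediate
22 | C7 tert-butyldimethylsilyl ether of 21 | O=S(=O)(C/C=C(\C)CC[C@@H](C(C)CO[Si](C)(C)C(C)(C)C)C/C=C(\C)CC[C@@H](O[Si](C)(C)C(C)(C)C)C(=C)CCl)c1ccccc1 | intermediate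
23 | C10 lithio derivative of 22 (not isolated) | [Li+].O=S(=O)([CH-]/C=C(\C)CC[C@@H](C(C)CO[Si](C)(C)C(C)(C)C)C/C=C(\C)CC[C@@H](O[Si](C)(C)C(C)(C)C)C(=C)CCl)c1ccccc1 | intermediate
24 | (1R,3E,7R,11E)-7,16-bis(tert-butyldimethylsilyloxy)-10-(phenylsulfonyl)cembra-3,8(19),11-triene (C10 and C15 epimers) | C=C1CC(/C=C(\C)CC[C@@H](C(C)CO[Si](C)(C)C(C)(C)C)C/C=C(\C)CC[C@H]1O[Si](C)(C)C(C)(C)C)S(=O)(=O)c1ccccc1 | intermediate
25 | (1R,3E,7R,11E)-7,16-bis(tert-butyldimethylsilyloxy)cembra-3,8(19),11-triene | C=C1CC/C=C(\C)CC[C@@H](C(C)CO[Si](C)(C)C(C)(C)C)C/C=C(\C)CC[C@H]1O[Si](C)(C)C(C)(C)C | intermediate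
26 | (1R,3E,7R,11E)-7-(tert-butyldimethylsilyloxy)cembra-3,8(19),11-trien-16-ol | C=C1CC/C=C(\C)CC[C@@H](C(C)CO)C/C=C(\C)CC[C@H]1O[Si](C)(C)C(C)(C)C | intermediate
27 | (1R,3E,7R,11E)-7-(tert-butyldimethylsilyloxy)cembra-3,8(19),11-trien-16-al (not isolated) | C=C1CC/C=C(\C)CC[C@@H](C(C)C=O)C/C=C(\C)CC[C@H]1O[Si](C)(C)C(C)(C)C | intermediate
28 | (1R,3E,7R,11E)-7-(tert-butyldimethylsilyloxy)cembra-3,8(19),11-trien-16-oic acid | C=C1CC/C=C(\C)CC[C@@H](C(C)C(=O)O)C/C=C(\C)CC[C@H]1O[Si](C)(C)C(C)(C)C | intermediate
29 | (1R,3S,4S,7R,11S,12S)-3,4:11,12-diepoxy-7-(tert-butyldimethylsilyloxy)cembr-8(19)-en-16-oic acid (not isolated) | C=C1CC[C@@H]2O[C@@]2(C)CC[C@@H](C(C)C(=O)O)C[C@@H]2O[C@@]2(C)CC[C@H]1O[Si](C)(C)C(C)(C)C | intermediate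
30 | 7-O-tert-butyldimethylsilyl ether of the target, both C15 epimers | C=C1CC[C@@H]2O[C@@]2(C)CC[C@@H]2C[C@@H](OC(=O)C2C)[C@@](C)(O)CC[C@H]1O[Si](C)(C)C(C)(C)C | intermediate
31 | 7-O-tert-butyldimethylsilyl ether of the target, 15S | C=C1CC[C@@H]2O[C@@]2(C)CC[C@@H]2C[C@@H](OC(=O)[C@H]2C)[C@@](C)(O)CC[C@H]1O[Si](C)(C)C(C)(C)C | intermediate
32 | (1R,3R,4S,7R,11S,12S,15S)-11,12-epoxy-4,7-dihydroxycembr-8(19)-en-16,3-olide (CNP0262409.1) | C=C1CC[C@@H]2O[C@@]2(C)CC[C@@H]2C[C@@H](OC(=O)[C@H]2C)[C@@](C)(O)CC[C@H]1O | target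

Total step count: 18
Longest linear sequence: 18 steps (1 to 32); all other building blocks (7, 9, 15, 18) are purchased.

Steps most likely to fail

Step 12. The process at risk is ring closure that is slow relative to intermolecular alkylation, so that oligomers form, or degradation of the allylic chloride in the strongly basic medium. The fallback replaces the base-driven SN2 closure by a metal-templated one (Tsuji–Trost allylic alkylation) and sets out from diol 19. Selective acetylation of the primary allylic alcohol (Ac2O, 2,4,6-collidine, CH2Cl2, −20 °C) gives the allylic acetate F1, and silylation (TBSOTf, 2,6-lutidine) gives its C7 silyl ether F2. F2 is deprotonated at C10 with NaH in THF and added slowly to Pd(PPh3)4 and dppe in THF at reflux. Zerovalent palladium ionises the acetate to a 2-substituted π-allyl complex with equivalent termini, the sulfonyl anion attacks it on the metal template, and the route is rejoined at 24.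

Step 16. The process at risk is poor facial selectivity, if the conformation of the macrocycle overrides the chiral ketone at one alkene; the epoxide opening would then also take a wrong course, because it needs the 3,4-epoxide on the correct face. The fallback oxidises C3=C4 on the open chain, where the ketone meets an unbiased alkene, and sets out from 22. The ent-Shi conditions of step 16 should epoxidise only C3=C4, since the other two alkenes carry electron-withdrawing allylic groups, to give the open-chain epoxide F3. Ring closure as in step 12 gives the macrocyclic epoxy sulfone F4. Desulfonylation with Pd(PPh3)4 and NaBH4 (LiBHEt3 would open the epoxide) gives the epoxy diene F5, and NH4F in MeOH frees the primary alcohol F6. Oxidation as in step 15 gives the epoxy acid F7, which lactonises as in step 16 to the hydroxy lactone F8. One ent-Shi epoxidation of the remaining C11=C12 alkene then rejoins the route at 30.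

Step 9. The process at risk is insufficient facial selectivity of the ligand-controlled addition, which would leave C7 epimers. The fallback sets C7 by ketone reduction and sets out from aldehyde 17. Coupling with 18 without the chiral ligand (CrCl2, NiCl2 cat., DMF) gives the C7-epimeric diol F9, and chlorination as in step 10 gives the C7-epimeric chloride F10. Dess–Martin oxidation gives the α-methylene ketone F11. Corey–Bakshi–Shibata reduction ((S)-methyl oxazaborolidine, BH3·SMe2, toluene, −40 °C), in which the branched alkenyl group acts as the large substituent, should give the 7R alcohol and rejoin the route at 21.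

Further compounds
F1 | step 12 | primary allylic (C9) acetate of diol 19, free 7R alcohol | O=S(=O)(C/C=C(\C)CC[C@@H](C(C)CO[Si](C)(C)C(C)(C)C)C/C=C(\C)CC[C@@H](O)C(=C)COC(C)=O)c1ccccc1
F2 | step 12 | C7 tert-butyldimethylsilyl ether of F1 | O=S(=O)(C/C=C(\C)CC[C@@H](C(C)CO[Si](C)(C)C(C)(C)C)C/C=C(\C)CC[C@@H](O[Si](C)(C)C(C)(C)C)C(=C)COC(C)=O)c1ccccc1
F3 | step 16 | (3S,4S)-3,4-epoxide of open-chain chloro sulfone 22 | O=S(=O)(C/C=C(\C)CC[C@@H](C(C)CO[Si](C)(C)C(C)(C)C)C[C@@H]1O[C@@]1(C)CC[C@@H](O[Si](C)(C)C(C)(C)C)C(=C)CCl)c1ccccc1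
F4 | step 16 | (1R,3S,4S,7R,11E)-3,4-epoxy-7,16-bis(tert-butyldimethylsilyloxy)-10-(phenylsulfonyl)cembra-8(19),11-diene | C=C1CC(/C=C(\C)CC[C@@H](C(C)CO[Si](C)(C)C(C)(C)C)C[C@@H]2O[C@@]2(C)CC[C@H]1O[Si](C)(C)C(C)(C)C)S(=O)(=O)c1ccccc1
F5 | step 16 | (1R,3S,4S,7R,11E)-3,4-epoxy-7,16-bis(tert-butyldimethylsilyloxy)cembra-8(19),11-diene | C=C1CC/C=C(\C)CC[C@@H](C(C)CO[Si](C)(C)C(C)(C)C)C[C@@H]2O[C@@]2(C)CC[C@H]1O[Si](C)(C)C(C)(C)C
F6 | step 16 | (1R,3S,4S,7R,11E)-3,4-epoxy-7-(tert-butyldimethylsilyloxy)cembra-8(19),11-dien-16-ol | C=C1CC/C=C(\C)CC[C@@H](C(C)CO)C[C@@H]2O[C@@]2(C)CC[C@H]1O[Si](C)(C)C(C)(C)C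
F7 | step 16 | (1R,3S,4S,7R,11E)-3,4-epoxy-7-(tert-butyldimethylsilyloxy)cembra-8(19),11-dien-16-oic acid | C=C1CC/C=C(\C)CC[C@@H](C(C)C(=O)O)C[C@@H]2O[C@@]2(C)CC[C@H]1O[Si](C)(C)C(C)(C)C
F8 | step 16 | (1R,3R,4S,7R,11E)-4-hydroxy-7-(tert-butyldimethylsilyloxy)cembra-8(19),11-dien-16,3-olide, both C15 epimers | C=C1CC/C=C(\C)CC[C@@H]2C[C@@H](OC(=O)C2C)[C@@](C)(O)CC[C@H]1O[Si](C)(C)C(C)(C)C
F9 | step 9 | diol 19 as a mixture of C7 epimers | O=S(=O)(C/C=C(\C)CC[C@@H](C(C)CO[Si](C)(C)C(C)(C)C)C/C=C(\C)CCC(O)C(=C)CO)c1ccccc1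
F10 | step 9 | chloro alcohol 21 as a mixture of C7 epimers | O=S(=O)(C/C=C(\C)CC[C@@H](C(C)CO[Si](C)(C)C(C)(C)C)C/C=C(\C)CCC(O)C(=C)CCl)c1ccccc1
F11 | step 9 | C7 ketone of F10 (2-chloromethyl enone) | O=S(=O)(C/C=C(\C)CC[C@@H](C(C)CO[Si](C)(C)C(C)(C)C)C/C=C(\C)CCC(=O)C(=C)CCl)c1ccccc1
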